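**Retrosynthetic overview**

1. Target 13 is a twofold-symmetric, all-trans oxolane (ring O1–C2–C3–C4–C5). The route rests on its two exocyclic hydroxymethyl carbons, C9 on ring carbon C3 and C9' on ring carbon C4: C3 and C4 are the two α-carbons of a symmetrical 1,4-diaryl-butane-1,4-dione whose carbonyl carbons become C2 and C5.
2. Last disconnection (the only ring that is made): the benzylic bonds O1–C2 and O1–C5, back to a 1,4-diaryl-1,4-diol; acid closes it under thermodynamic control, so the (3R,4R) centres dictate 2S and 5S.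
3. Key disconnection: C3–C9 and C4–C9' go back to two molecules of formaldehyde and the (1Z,3Z)-bis(trimethylsilyl) dienol ether 5 of the diketone, joined by a twofold hydroxymethylation under Sc(OTf)3 and a chiral bipyridine diol that sets both stereocentres.
4. The C3–C4 bond comes from oxidative dimerisation of two molecules of O-benzyl acetosyringone through its lithium enolate. Both arenes are bought; the oxolane is formed in step 7.

Key step: step 4

Assumption: commercial 35% aqueous formaldehyde serves as 6, and the (R,R) enantiomer of the bipyridine diol is taken to deliver the R configuration at each new centre by analogy with acyclic (Z)-silyl enol ethers of aryl ketones; if a correlation of 8 shows the opposite sense, the (S,S) ligand is used with no other change.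

**Route**

Step 1
Reactants: 1 acetosyringone, 1-(4-hydroxy-3,5-dimethoxyphenyl)ethan-1-one
Product: 2 1-[4-(benzyloxy)-3,5-dimethoxyphenyl]ethan-1-one
Conditions: BnBr (1.2 equiv), K2CO3 (2 equiv), DMF, 60 °C
Reagents that add atoms: benzyl bromide, BrCc1ccccc1
Why: Williamson ether synthesis, in which the phenoxide displaces bromide (SN2); the benzyl ether masks the acidic phenol through the enolate, silyl triflate and Lewis acid steps and is removable by hydrogenolysis at the end.

Step 2
Reactants: 2 1-[4-(benzyloxy)-3,5-dimethoxyphenyl]ethan-1-one (two molecules are joined; the second is entered below)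
Product: 4 1,4-bis[4-(benzyloxy)-3,5-dimethoxyphenyl]butane-1,4-dione, via lithium enolate 3 (not isolated)
Conditions: LDA (1.05 equiv), THF, −78 °C; then CuCl2 (1.1 equiv), DMF, −78 °C → rt
Reagents that add atoms: second molecule of ketone 2 (coupled as its lithium enolate 3), 1-[4-(benzyloxy)-3,5-dimethoxyphenyl]ethan-1-one, CC(=O)c1cc(OC)c(OCc2ccccc2)c(OC)c1
Why: Oxidative enolate homocoupling (Saegusa type), in which divalent copper oxidises each lithium enolate by one electron and two α-keto radicals or copper enolates couple at carbon, so that two molecules of 2 are joined through their methyl carbons as the C2–C3 bond of the symmetrical 1,4-diketone.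

Step 3
Reactants: 4 1,4-bis[4-(benzyloxy)-3,5-dimethoxyphenyl]butane-1,4-dione
Product: 5 (1Z,3Z)-1,4-bis[4-(benzyloxy)-3,5-dimethoxyphenyl]-1,4-bis(trimethylsilyloxy)buta-1,3-diene
Conditions: TMSOTf (2.4 equiv), Et3N (3.5 equiv), CH2Cl2, 0 °C → rt; non-aqueous work-up (pentane, filtration under argon), used crude
Reagents that add atoms: trimethylsilyl trifluoromethanesulfonate, C[Si](C)(C)OS(=O)(=O)C(F)(F)F
Why: Soft enolisation to silyl enol ethers (O-silylation of each carbonyl, then deprotonation by Et3N); the second enolisation gives the conjugated diene, and each double bond should adopt the Z geometry, aryl trans to the vinylic carbon substituent, that aryl ketone silyl enol ethers prefer under these equilibrating conditions.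

Step 4
Reactants: 5 (1Z,3Z)-1,4-bis[4-(benzyloxy)-3,5-dimethoxyphenyl]-1,4-bis(trimethylsilyloxy)buta-1,3-diene; 6 formaldehyde (35% aqueous; two molecules are incorporated)
Product: 8 (2R,3R)-1,4-bis[4-(benzyloxy)-3,5-dimethoxyphenyl]-2,3-bis(hydroxymethyl)butane-1,4-dione, via mono-adduct silyl enol ether 7 (not isolated)
Conditions: Sc(OTf)3 (20 mol%), (R,R)-6,6'-bis(1-hydroxy-2,2-dimethylpropyl)-2,2'-bipyridine (24 mol%), 35% aq. HCHO (10 equiv), DME/H2O 9:1, −20 °C; cold extractive work-up, crude taken into step 5 at once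
Reagents that add atoms: formaldehyde (6), C=O
Why: Proposed new method: the chiral aqua complex of trivalent scandium formed from Sc(OTf)3 and the bipyridine diol activates formaldehyde, and one (Z)-silyl enol ether terminus of 5 attacks it through C2 in an open-transition-state Mukaiyama aldol, water taking up the silyl group to leave the C1 ketone of mono-adduct 7, whose remaining (Z)-silyl enol ether then reacts in the same way through C3. The closest known reaction type is the scandium-catalysed enantioselective hydroxymethylation of (Z)-silyl enol ethers of acyclic aryl ketones with aqueous formaldehyde, used here twice on a 1,4-bis(silyloxy)-1,3-diene, a substrate class on which it has not been shown. No ring is closed; the step forms the two skeletal bonds C2–CH2OH and C3–CH2OH, which become C3–C9 and C4–C9' of the oxolane. Each new stereocentre (C2, then C3) is set by the ligand, which shields one enantioface of the reacting enol ether carbon, so both should be R and give the twofold-symmetric diketone. The step needs site selectivity for C2 and C3 (each is the nucleophilic β-carbon of its own enol ether, while C1 and C4 are fully substituted), catalyst control over the resident centre in the second addition, and aldol addition faster than protodesilylation, which the low temperature and the excess of formaldehyde are meant to secure. An error in either addition ends up in the meso diastereomer, which is separable and so should raise the enantiomeric purity of 8.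

Step 5
Reactants: 8 (2R,3R)-1,4-bis[4-(benzyloxy)-3,5-dimethoxyphenyl]-2,3-bis(hydroxymethyl)butane-1,4-dione
Product: 9 (2R,3R)-1,4-bis[4-(benzyloxy)-3,5-dimethoxyphenyl]-2,3-bis({[tert-butyl(diphenyl)silyl]oxy}methyl)butane-1,4-dione
Conditions: TBDPSCl (2.5 equiv), imidazole (5 equiv), CH2Cl2, 0 °C → rt
Reagents that add atoms: tert-butyl(chloro)diphenylsilane, CC(C)(C)[Si](Cl)(c1ccccc1)c1ccccc1
Why: Silylation of the primary alcohols through the N-silylimidazolium species under weakly basic conditions that should not epimerise or cleave the β-hydroxy ketone; the open diketone is trapped before it forms hemiketals, and the bulky, acid-stable silyl ether is chosen so that its oxygen stays a poor nucleophile in step 7.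

Step 6
Reactants: 9 (2R,3R)-1,4-bis[4-(benzyloxy)-3,5-dimethoxyphenyl]-2,3-bis({[tert-butyl(diphenyl)silyl]oxy}methyl)butane-1,4-dione
Product: 10 (2R,3R)-1,4-bis[4-(benzyloxy)-3,5-dimethoxyphenyl]-2,3-bis({[tert-butyl(diphenyl)silyl]oxy}methyl)butane-1,4-diol, mixture of epimers at C1 and C4
Conditions: NaBH4 (3 equiv), CeCl3·7H2O (2 equiv), MeOH/THF 1:1, −40 → 0 °C
Reagents that add atoms: none
Why: Luche-type borohydride reduction of the aryl ketones, fast and nearly neutral so that hydride delivery should outrun enolisation at the α-centres; the two carbinol centres form without control, which is harmless because both are reset in step 7.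

Step 7
Reactants: 10 (2R,3R)-1,4-bis[4-(benzyloxy)-3,5-dimethoxyphenyl]-2,3-bis({[tert-butyl(diphenyl)silyl]oxy}methyl)butane-1,4-diol
Product: 11 (2S,3R,4R,5S)-2,5-bis[4-(benzyloxy)-3,5-dimethoxyphenyl]-3,4-bis({[tert-butyl(diphenyl)silyl]oxy}methyl)oxolane
Conditions: BF3·OEt2 (0.3 equiv), CH2Cl2, −20 → 20 °C, held until the isomer ratio no longer changes; aq. NaHCO3
Reagents that add atoms: none
Why: Acid-mediated dehydrative cycloetherification (SN1) of a 1,4-diaryl-1,4-diol, in which one benzylic carbinol ionises to the alkoxyaryl-stabilised cation and the other hydroxyl closes the five-membered ring; since the benzylic C–O bonds of the oxolane re-ionise under the acid, C2 and C5 should equilibrate to the all-trans isomer with each aryl group trans to its neighbouring silyloxymethyl group, so the fixed (3R,4R) centres set both as S.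

Step 8
Reactants: 11 (2S,3R,4R,5S)-2,5-bis[4-(benzyloxy)-3,5-dimethoxyphenyl]-3,4-bis({[tert-butyl(diphenyl)silyl]oxy}methyl)oxolane
Product: 12 [(2S,3R,4R,5S)-2,5-bis[4-(benzyloxy)-3,5-dimethoxyphenyl]oxolane-3,4-diyl]dimethanol
Conditions: TBAF (3 equiv), THF, 0 °C → rt
Reagents that add atoms: none
Why: Fluoride-mediated cleavage of the silyl ethers, driven by Si–F bond formation; the aryl benzyl ethers and the oxolane are inert, and the phenols stay masked so that no phenoxide can open the benzylic ether positions.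

Step 9
Reactants: 12 [(2S,3R,4R,5S)-2,5-bis[4-(benzyloxy)-3,5-dimethoxyphenyl]oxolane-3,4-diyl]dimethanol
Product: 13 huazhongilexin, [(2S,3R,4R,5S)-2,5-bis(4-hydroxy-3,5-dimethoxyphenyl)oxolane-3,4-diyl]dimethanol
Conditions: H2 (1 atm), Pd/C (10 wt%), EtOAc/MeOH, rt, stopped after uptake of two equivalents
Reagents that add atoms: none
Why: Catalytic hydrogenolysis of the aryl benzyl ethers under neutral conditions, which should be faster than cleavage of the benzylic C–O bonds of the oxolane and touches no stereocentre.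

**Compound list**

1 | acetosyringone, 1-(4-hydroxy-3,5-dimethoxyphenyl)ethan-1-one | CC(=O)c1cc(OC)c(O)c(OC)c1 | starting material
2 | 1-[4-(benzyloxy)-3,5-dimethoxyphenyl]ethan-1-one | CC(=O)c1cc(OC)c(OCc2ccccc2)c(OC)c1 | intermediate
3 | lithium 1-[4-(benzyloxy)-3,5-dimethoxyphenyl]ethen-1-olate | C=C(O[Li])c1cc(OC)c(OCc2ccccc2)c(OC)c1 | intermediate (not isolated)
4 | 1,4-bis[4-(benzyloxy)-3,5-dimethoxyphenyl]butane-1,4-dione | O=C(CCC(=O)c1cc(OC)c(OCc2ccccc2)c(OC)c1)c1cc(OC)c(OCc2ccccc2)c(OC)c1 | intermediate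
5 | (1Z,3Z)-1,4-bis[4-(benzyloxy)-3,5-dimethoxyphenyl]-1,4-bis(trimethylsilyloxy)buta-1,3-diene | C[Si](C)(C)O/C(=C\C=C(\c1cc(OC)c(OCc2ccccc2)c(OC)c1)O[Si](C)(C)C)c1cc(OC)c(OCc2ccccc2)c(OC)c1 | intermediate
6 | formaldehyde (35% aqueous) | C=O | starting material
7 | (2R,3Z)-1,4-bis[4-(benzyloxy)-3,5-dimethoxyphenyl]-2-(hydroxymethyl)-4-(trimethylsilyloxy)but-3-en-1-one | O=C(c1cc(OC)c(OCc2ccccc2)c(OC)c1)[C@@H](CO)/C=C(\O[Si](C)(C)C)c1cc(OC)c(OCc2ccccc2)c(OC)c1 | intermediate (not isolated)
8 | (2R,3R)-1,4-bis[4-(benzyloxy)-3,5-dimethoxyphenyl]-2,3-bis(hydroxymethyl)butane-1,4-dione | O=C(c1cc(OC)c(OCc2ccccc2)c(OC)c1)[C@@H](CO)[C@H](CO)C(=O)c1cc(OC)c(OCc2ccccc2)c(OC)c1 | intermediate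
9 | (2R,3R)-1,4-bis[4-(benzyloxy)-3,5-dimethoxyphenyl]-2,3-bis({[tert-butyl(diphenyl)silyl]oxy}methyl)butane-1,4-dione | O=C(c1cc(OC)c(OCc2ccccc2)c(OC)c1)[C@@H](CO[Si](c3ccccc3)(c4ccccc4)C(C)(C)C)[C@H](CO[Si](c5ccccc5)(c6ccccc6)C(C)(C)C)C(=O)c1cc(OC)c(OCc2ccccc2)c(OC)c1 | intermediate
10 | (2R,3R)-1,4-bis[4-(benzyloxy)-3,5-dimethoxyphenyl]-2,3-bis({[tert-butyl(diphenyl)silyl]oxy}methyl)butane-1,4-diol, C1/C4 epimer mixture | OC(c1cc(OC)c(OCc2ccccc2)c(OC)c1)[C@@H](CO[Si](c3ccccc3)(c4ccccc4)C(C)(C)C)[C@H](CO[Si](c5ccccc5)(c6ccccc6)C(C)(C)C)C(O)c1cc(OC)c(OCc2ccccc2)c(OC)c1 | intermediate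
11 | (2S,3R,4R,5S)-2,5-bis[4-(benzyloxy)-3,5-dimethoxyphenyl]-3,4-bis({[tert-butyl(diphenyl)silyl]oxy}methyl)oxolane | COc1cc([C@H]2O[C@H](c3cc(OC)c(OCc4ccccc4)c(OC)c3)[C@@H](CO[Si](c5ccccc5)(c6ccccc6)C(C)(C)C)[C@@H]2CO[Si](c7ccccc7)(c8ccccc8)C(C)(C)C)cc(OC)c1OCc1ccccc1 | intermediate
12 | [(2S,3R,4R,5S)-2,5-bis[4-(benzyloxy)-3,5-dimethoxyphenyl]oxolane-3,4-diyl]dimethanol | COc1cc([C@H]2O[C@H](c3cc(OC)c(OCc4ccccc4)c(OC)c3)[C@@H](CO)[C@@H]2CO)cc(OC)c1OCc1ccccc1 | intermediate
13 | huazhongilexin, [(2S,3R,4R,5S)-2,5-bis(4-hydroxy-3,5-dimethoxyphenyl)oxolane-3,4-diyl]dimethanol | COc1cc([C@H]2O[C@H](c3cc(OC)c(O)c(OC)c3)[C@@H](CO)[C@@H]2CO)cc(OC)c1O | target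

**Step count**

Total step count: 9. Longest linear sequence: 9 steps (1 to 13).

**Steps most likely to fail**

Step 4 (the step carrying the new-method label). Three processes may defeat it. Protodesilylation of one or both enol ethers in the aqueous medium may outrun C–C bond formation. The second addition may be steered by the adjacent resident centre against the catalyst, which would enrich the meso diastereomer. The doubly α-branched β-hydroxy ketone may epimerise or lose formaldehyde by retro-aldol cleavage during work-up. The fallback uses only the established hydroxymethylation of mono-silyl enol ethers of acyclic aryl ketones, one bond at a time; it sets out from 4 and returns at 9. Diketone 4 is mono-enolised with LiHMDS (1.0 equiv) and TMSCl in THF at −78 °C to (3Z)-1,4-bis[4-(benzyloxy)-3,5-dimethoxyphenyl]-4-(trimethylsilyloxy)but-3-en-1-one F1, with unreacted 4 recycled. F1 is hydroxymethylated with aqueous formaldehyde under Sc(OTf)3 and the same ligand to (2R)-1,4-bis[4-(benzyloxy)-3,5-dimethoxyphenyl]-2-(hydroxymethyl)butane-1,4-dione F2. F2 is silylated with TBDPSCl and imidazole to (2R)-1,4-bis[4-(benzyloxy)-3,5-dimethoxyphenyl]-2-({[tert-butyl(diphenyl)silyl]oxy}methyl)butane-1,4-dione F3. Kinetic deprotonation of the remaining methylene (LiHMDS with TMSCl present, −78 °C), which should be favoured over the hindered methine, gives (2R,3Z)-1,4-bis[4-(benzyloxy)-3,5-dimethoxyphenyl]-2-({[tert-butyl(diphenyl)silyl]oxy}methyl)-4-(trimethylsilyloxy)but-3-en-1-one F4. A second catalytic hydroxymethylation gives (2R,3R)-1,4-bis[4-(benzyloxy)-3,5-dimethoxyphenyl]-2-({[tert-butyl(diphenyl)silyl]oxy}methyl)-3-(hydroxymethyl)butane-1,4-dione F5, and silylation of its free hydroxyl with TBDPSCl and imidazole gives 9.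

Step 7. The benzyloxy group, flanked by two methoxy groups, is twisted out of the ring plane and donates weakly, so re-ionisation of the oxolane may be too slow for C2 and C5 to equilibrate, leaving epimers. Harsher acid invites capture of the cation by the other arene (Friedel–Crafts closure to an aryltetralin) or by a silyl ether oxygen. The fallback runs the closure through a p-quinone methide, which forms under much milder acid; it sets out from 10 and returns at 13. Hydrogenolysis of 10 (H2, Pd/C, EtOAc, neutral) removes the aryl benzyl ethers and gives (2R,3R)-1,4-bis(4-hydroxy-3,5-dimethoxyphenyl)-2,3-bis({[tert-butyl(diphenyl)silyl]oxy}methyl)butane-1,4-diol F6. Catalytic TsOH in CH2Cl2 at rt should ionise the p-hydroxybenzylic carbinols reversibly and close the ring to the all-trans 4,4'-[(2S,3R,4R,5S)-3,4-bis({[tert-butyl(diphenyl)silyl]oxy}methyl)oxolane-2,5-diyl]bis(2,6-dimethoxyphenol) F7. Desilylation of F7 with TBAF buffered by AcOH in THF gives 13.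

Step 3. Under the silyl triflate the mono-enol ether may cyclise onto the second carbonyl and dehydrate to the 2,5-diarylfuran (Paal–Knorr pathway). The electron-rich diene may also hydrolyse or air-oxidise during isolation, or form as a mixture of geometries. The fallback makes the diene by reduction and not by enolisation; it sets out from 4 and returns at 5. α-Bromination of 4 with CuBr2 (2 equiv, EtOAc/CHCl3, reflux) gives 2-bromo-1,4-bis[4-(benzyloxy)-3,5-dimethoxyphenyl]butane-1,4-dione F8. Et3N in CH2Cl2 eliminates HBr from F8 to (2E)-1,4-bis[4-(benzyloxy)-3,5-dimethoxyphenyl]but-2-ene-1,4-dione F9. Reductive bis-O-silylation of F9 with Zn dust and TMSCl in THF at 0 °C, the open-chain counterpart of the reduction of a quinone to a bis-silyl hydroquinone, should give 5 from the s-cis enone conformers.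

**Further compounds**

F1 | step 4 | (3Z)-1,4-bis[4-(benzyloxy)-3,5-dimethoxyphenyl]-4-(trimethylsilyloxy)but-3-en-1-one | O=C(C/C=C(\O[Si](C)(C)C)c1cc(OC)c(OCc2ccccc2)c(OC)c1)c1cc(OC)c(OCc2ccccc2)c(OC)c1
F2 | step 4 | (2R)-1,4-bis[4-(benzyloxy)-3,5-dimethoxyphenyl]-2-(hydroxymethyl)butane-1,4-dione | O=C(c1cc(OC)c(OCc2ccccc2)c(OC)c1)[C@@H](CO)CC(=O)c1cc(OC)c(OCc2ccccc2)c(OC)c1
F3 | step 4 | (2R)-1,4-bis[4-(benzyloxy)-3,5-dimethoxyphenyl]-2-({[tert-butyl(diphenyl)silyl]oxy}methyl)butane-1,4-dione | O=C(c1cc(OC)c(OCc2ccccc2)c(OC)c1)[C@@H](CO[Si](c3ccccc3)(c4ccccc4)C(C)(C)C)CC(=O)c1cc(OC)c(OCc2ccccc2)c(OC)c1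
F4 | step 4 | (2R,3Z)-1,4-bis[4-(benzyloxy)-3,5-dimethoxyphenyl]-2-({[tert-butyl(diphenyl)silyl]oxy}methyl)-4-(trimethylsilyloxy)but-3-en-1-one | O=C(c1cc(OC)c(OCc2ccccc2)c(OC)c1)[C@@H](CO[Si](c3ccccc3)(c4ccccc4)C(C)(C)C)/C=C(\O[Si](C)(C)C)c1cc(OC)c(OCc2ccccc2)c(OC)c1
F5 | step 4 | (2R,3R)-1,4-bis[4-(benzyloxy)-3,5-dimethoxyphenyl]-2-({[tert-butyl(diphenyl)silyl]oxy}methyl)-3-(hydroxymethyl)butane-1,4-dione | O=C(c1cc(OC)c(OCc2ccccc2)c(OC)c1)[C@@H](CO[Si](c3ccccc3)(c4ccccc4)C(C)(C)C)[C@H](CO)C(=O)c1cc(OC)c(OCc2ccccc2)c(OC)c1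
F6 | step 7 | (2R,3R)-1,4-bis(4-hydroxy-3,5-dimethoxyphenyl)-2,3-bis({[tert-butyl(diphenyl)silyl]oxy}methyl)butane-1,4-diol, C1/C4 epimer mixture | OC(c1cc(OC)c(O)c(OC)c1)[C@@H](CO[Si](c2ccccc2)(c3ccccc3)C(C)(C)C)[C@H](CO[Si](c4ccccc4)(c5ccccc5)C(C)(C)C)C(O)c1cc(OC)c(O)c(OC)c1
F7 | step 7 | 4,4'-[(2S,3R,4R,5S)-3,4-bis({[tert-butyl(diphenyl)silyl]oxy}methyl)oxolane-2,5-diyl]bis(2,6-dimethoxyphenol) | COc1cc([C@H]2O[C@H](c3cc(OC)c(O)c(OC)c3)[C@@H](CO[Si](c4ccccc4)(c5ccccc5)C(C)(C)C)[C@@H]2CO[Si](c6ccccc6)(c7ccccc7)C(C)(C)C)cc(OC)c1O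
F8 | step 3 | 2-bromo-1,4-bis[4-(benzyloxy)-3,5-dimethoxyphenyl]butane-1,4-dione (racemic) | O=C(c1cc(OC)c(OCc2ccccc2)c(OC)c1)C(Br)CC(=O)c1cc(OC)c(OCc2ccccc2)c(OC)c1
F9 | step 3 | (2E)-1,4-bis[4-(benzyloxy)-3,5-dimethoxyphenyl]but-2-ene-1,4-dione | O=C(/C=C/C(=O)c1cc(OC)c(OCc2ccccc2)c(OC)c1)c1cc(OC)c(OCc2ccccc2)c(OC)c1
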